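Readings and results stem from a simulated flask from invented constants, noise included.

Product was what I followed in the runs below, and what I had to foretell for the noon flask, which has less starting material and more free catalyst.

| flask | starting material | reagent | free catalyst | product | time |
|---|---|---|---|---|---|
| midnight | 0.0500 M | 0.0750 M | 5.00 × 10⁻⁴ M |  |  |
| dawn | 0.0500 M | 0.0750 M | 5.00 × 10⁻⁴ M | 0.0150 M |  |
| dusk | 0.0500 M | 0.0370 M | 5.00 × 10⁻⁴ M |  |  |
| autumn | 0.0500 M | 0.0750 M | 0.00100 M |  |  |
| noon | 0.0170 M | 0.0750 M | 0.00150 M |  | 13 min |

- midnight run (time / min: [product] / M): 2.6: 0.0081; 5.2: 0.0126; 7.8: 0.0159; 10: 0.0178; 13: 0.0210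
- dawn run (time / min: [product] / M): 2.6: 0.0224; 5.2: 0.0274; 7.8: 0.0309; 10: 0.0331; 13: 0.0355
- dusk run (time / min: [product] / M): 2.6: 0.0123; 5.2: 0.0190; 7.8: 0.0248; 10: 0.0273; 13: 0.0310
- autumn run (time / min: [product] / M): 2.6: 0.0127; 5.2: 0.0179; 7.8: 0.0221; 10: 0.0239; 13: 0.0259

(standard deviation of a reading: 3 × 10⁻⁴ M)

- Overall: starting material + reagent -> product, with free catalyst as catalyst.
- Constant volume, constant temperature.
- A reading of a species includes what of it is bound.
- An order is taken over about fifteen percent of the charge, up and down.

* reaction order in [free catalyst] at the outset, round the charge of the midnight run, defined at two percent of the starting material turned into product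
* reaction order in [reagent] at the outset, round the charge of the midnight run, defined at two percent of the starting material turned into product
* product in the noon run at 13 min, as a share of the starting material charged

I asked first whether product interferes. The dawn run, charged with 0.0150 M of product, had made 0.0124 M more at 5.2 min, and the midnight run read 0.0126 M at 5.2 min; that gap of 2.00 × 10⁻⁴ M lies inside the scatter of 3 × 10⁻⁴ M, so I left product out of the reckoning.

Next I asked what free catalyst buys. The autumn run, with twice the free catalyst of the midnight run, read 0.0127 M at 2.6 min and the midnight run read 0.0126 M at 5.2 min, so nearly equal product took 2.00 times as long at the lower charge, which I read as an order of 1.00 in c(free catalyst). The comparison did not drift: the autumn run read 0.0179 M at 5.2 min and the midnight run 0.0178 M at 10 min, a time ratio of 1.92 against a ratio of charges of 2.00. For the noon flask, 13 min at its charge comes to 39.0 min of the midnight run; I call this the catalyst clock, a flask's time multiplied by its charge of free catalyst over the midnight charge.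

Last I asked what dilution does. The dusk run, with c(reagent) at 0.0370 M, read 0.0123 M at 2.6 min and 0.0190 M at 5.2 min, so by interpolation it passed 0.0126 M at about 2.72 min, earlier than the 5.2 min of the midnight run, and I read from this an order of −0.919 in c(reagent). The runs so far hold starting material at 0.0500 M, so I assumed that the ratio c(reagent)/c(starting material) is what counts. That ratio is 1.50 at midnight and 4.41 at noon, which multiplies the clock by 0.371 and leaves 14.5 min. Extending the midnight readings on the logarithm of time, I committed to 44.0%.

The forecast gave 0.93, −0.6 and 58%, “assuming roughly first order in substrate”. That 58% is what the midnight run gives with its clock scaled as if first order in everything but starting material, and it differs from my figure.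

The simulation gave 1.0, −0.90 and 46.4%.

    free catalyst + starting material → loaded catalyst + by-product (498.0 M⁻¹ min⁻¹)
    loaded catalyst + reagent → product + free catalyst (4968 M⁻¹ min⁻¹)
    starting material + reagent ⇌ idle substrate-reagent adduct, settled at all times (45.90 M⁻¹)
    2 free catalyst → 2 spent catalyst (247.8 M⁻¹ min⁻¹)

The noon flask ran 39.0 min on the catalyst clock, past the 22.6 min at which the midnight run reached half of its starting material, yet it stood at 46.4%. Two steps together held it there: the pairing of starting material with reagent to the idle substrate-reagent adduct, and the step from free catalyst to spent catalyst. Without the step to spent catalyst the noon flask gave 92.5%, and without the pairing, on the same 39.0 min, it gave 90.8%.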